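The cyclohexane ring is cut into a four-carbon unit C7–C2–C3–C4 (benzoyloxymethyl carbon, tertiary carbinol, secondary carbinol, benzoate carbon) and a three-carbon unit C1–C6–C5 (ketone, CH2, carbinol). The first is twofold-symmetric 1,4-bis(benzoyloxy)butane-2,3-dione, which already carries both benzoates; the second is 3-nitropropanal, its nitro carbon standing for the ring ketone. One catalytic operation joins them: an amine-catalysed anti-aldol addition forms C4–C5 and an intramolecular Henry reaction forms C1–C2, giving the ring. The step exploits the C1 ketone flanked by the alpha tertiary carbinol C2 and the beta carbinol C5, the retron of a nitroaldol adduct. Directed reduction at C3 and a Nef reaction finish the synthesis.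

Key step: step 4

Remark on the chemistry: atom labels C1–C7 are those defined above, not the locants of the systematic names; 3-nitropropanal is not commercially available, so it is made in step 3 and used at once.

Step 1
Reactants: 1 but-2-yne-1,4-diol; 2 benzoyl chloride (2.2 equiv in all)
Product: 3 but-2-yne-1,4-diyl dibenzoate
Conditions: BzCl (2.2 equiv), pyridine, DMAP (cat.), CH2Cl2, 0 °C to 20 °C
Reagents that add atoms: benzoyl chloride (second equivalent of 2), O=C(Cl)c1ccccc1
Why: Twofold esterification of the two primary hydroxyls, each with one equivalent of the acid chloride under pyridine and DMAP (acylation of an alcohol), should be clean, and no stereocentre is formed.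

Step 2
Reactants: 3 but-2-yne-1,4-diyl dibenzoate
Product: 4 2,3-dioxobutane-1,4-diyl dibenzoate
Conditions: RuCl3 (2 mol %), NaIO4 (2.5 equiv), EtOAc/MeCN/H2O, 0 °C
Reagents that add atoms: sodium periodate, [Na+].[O-]I(=O)(=O)=O
Why: RuO4 formed in the flask oxidises an internal alkyne to the 1,2-diketone (RuO4 alkyne oxidation), the electron-poor benzoates should survive, and no stereocentre is formed.

Step 3
Reactants: 5 acrolein
Product: 6 3-nitropropanal
Conditions: NaNO2, AcOH, THF/H2O, 0 °C
Reagents that add atoms: sodium nitrite, [Na+].[O-]N=O
Why: Conjugate (Michael) addition of nitrite to the enal under acetic acid buffering should give the beta-nitro aldehyde, which carries no stereocentre and is used fresh because base makes it lose nitrous acid.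

Step 4
Reactants: 4 2,3-dioxobutane-1,4-diyl dibenzoate; 6 3-nitropropanal
Product: 8 [(1S,3R,4R,6R)-3-(benzoyloxy)-1,4-dihydroxy-6-nitro-2-oxocyclohexyl]methyl benzoate, via open-chain anti-aldol adduct 7 (not isolated)
Conditions: (R)-5-(pyrrolidin-2-yl)-1H-tetrazole (20 mol %), 4 (2 equiv), DMF, 4 °C, 6 added slowly; then Et3N (10 mol %), 0 °C, same flask
Reagents that add atoms: none
Why: The amine catalyst condenses with one carbonyl of the twofold-symmetric diketone 4 to an E-enamine whose benzoyloxy-bearing carbon adds to the aldehyde of 6 (direct aldol addition, C4–C5), and after release of the catalyst the nitronate of the open-chain adduct 7 adds to the remote ketone (intramolecular Henry reaction, C1–C2). The closest known reaction types are the amine-catalysed anti-selective aldol addition of alpha-oxygenated ketones to aldehydes and the nitroaldol cyclisation of nitro ketoses to nitrocyclitols. The six-membered ring closes in the 6-exo-trig mode. C4 and C5 are set by the catalyst (a hydrogen-bonded chair-like transition state on the E-enamine gives the anti adduct, and the R-configured catalyst should give the 4R,5R pair by analogy with D-proline), the tertiary carbinol C2 is set in the reversible ring closure that puts CH2OBz equatorial and cis to the C4 benzoate, and the configuration at the nitro carbon is of no consequence because this carbon becomes the ketone. The step needs the aldehyde to serve as acceptor only and the nitronate to choose the remote over the near ketone; an excess of the enamine-forming diketone with slow addition of 6, and the lower strain of closure to the chair-like six-membered ring, should secure this.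

Step 5
Reactants: 8 [(1S,3R,4R,6R)-3-(benzoyloxy)-1,4-dihydroxy-6-nitro-2-oxocyclohexyl]methyl benzoate
Product: 9 [(1S,2S,3R,4R,6R)-3-(benzoyloxy)-1,2,4-trihydroxy-6-nitrocyclohexyl]methyl benzoate
Conditions: Me4NBH(OAc)3 (5 equiv), MeCN/AcOH, −30 °C
Reagents that add atoms: none
Why: In this Evans–Saksena reduction the secondary C5 hydroxyl, axial in the chair of 8, should exchange onto boron and deliver hydride to the C3 ketone from its own face, giving the 1,3-anti (ring-trans) diol, that is C3–OH cis to the C2 hydroxyl and trans to the C4 benzoate.

Step 6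
Reactants: 9 [(1S,2S,3R,4R,6R)-3-(benzoyloxy)-1,2,4-trihydroxy-6-nitrocyclohexyl]methyl benzoate
Product: 10 [(1S,2S,3R,4R)-3-(benzoyloxy)-1,2,4-trihydroxy-6-oxocyclohexyl]methyl benzoate (target)
Conditions: TiCl3 (aqueous HCl solution), NH4OAc, THF/H2O, 0 °C to 20 °C
Reagents that add atoms: water, O
Why: In this reductive Nef reaction TiCl3 should reduce the secondary nitro group through the oxime to the imine, which hydrolyses at pH 5–6 to the C1 ketone without base, so that retro-Henry cleavage, benzoate migration and beta-elimination of the C5 hydroxyl are avoided and no stereocentre is touched.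

Compound list
1 | but-2-yne-1,4-diol | OCC#CCO | starting material
2 | benzoyl chloride | O=C(Cl)c1ccccc1 | starting material
3 | but-2-yne-1,4-diyl dibenzoate | O=C(OCC#CCOC(=O)c1ccccc1)c1ccccc1 | intermediate
4 | 2,3-dioxobutane-1,4-diyl dibenzoate | O=C(OCC(=O)C(=O)COC(=O)c1ccccc1)c1ccccc1 | intermediate
5 | acrolein (prop-2-enal) | C=CC=O | starting material
6 | 3-nitropropanal | O=CCC[N+](=O)[O-] | intermediate
7 | (4R,5R)-5-hydroxy-7-nitro-2,3-dioxoheptane-1,4-diyl dibenzoate (open-chain anti-aldol adduct) | O=C(OCC(=O)C(=O)[C@H](OC(=O)c1ccccc1)[C@H](O)CC[N+](=O)[O-])c1ccccc1 | intermediate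
8 | [(1S,3R,4R,6R)-3-(benzoyloxy)-1,4-dihydroxy-6-nitro-2-oxocyclohexyl]methyl benzoate | O=C(OC[C@@]1(O)[C@H]([N+](=O)[O-])C[C@@H](O)[C@@H](OC(=O)c2ccccc2)C1=O)c1ccccc1 | intermediate
9 | [(1S,2S,3R,4R,6R)-3-(benzoyloxy)-1,2,4-trihydroxy-6-nitrocyclohexyl]methyl benzoate | O=C(OC[C@@]1(O)[C@H]([N+](=O)[O-])C[C@@H](O)[C@@H](OC(=O)c2ccccc2)[C@@H]1O)c1ccccc1 | intermediate
10 | [(1S,2S,3R,4R)-3-(benzoyloxy)-1,2,4-trihydroxy-6-oxocyclohexyl]methyl benzoate | O=C(OC[C@@]1(O)C(=O)C[C@@H](O)[C@@H](OC(=O)c2ccccc2)[C@@H]1O)c1ccccc1 | target

Total step count: 6.
Longest linear sequence: 5 steps (steps 1, 2, 4, 5, 6); step 3 supplies the second component.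

Steps most likely to fail

1. Step 4. The beta-nitro aldehyde may lose nitrous acid through its own enamine before it is captured. The anti selectivity of the aldol event may erode. The nitronate may close onto the nearer ketone and give a five-membered ring. The fallback separates the two bond formations and keeps 6 away from secondary amines. It sets out from 4, which TMSOTf and Et3N (CH2Cl2, 0 °C) should convert into (Z)-3-oxo-2-[(trimethylsilyl)oxy]but-1-ene-1,4-diyl dibenzoate F1. A Mukaiyama aldol addition of F1 to 6 follows under a BINOL–Ti(OiPr)4 Lewis acid, the enantiomer of BINOL being chosen that delivers the 4R,5R adduct (CH2Cl2, −78 °C). Aqueous work-up should give the open-chain adduct 7, now isolated. A separate Henry ring closure with NaHCO3 in THF/H2O at 0 °C comes back to the route at 8.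

2. Step 6. The reduction may stall at the oxime of the hindered nitro carbon, or the newly formed beta-hydroxy ketone may eliminate water. The fallback replaces the Nef reaction by an amine-to-ketone transamination and sets out from 9. Zn dust in aqueous HCl/EtOH at 0 °C should reduce the nitro group to [(1S,2S,3R,4R,6R)-6-amino-3-(benzoyloxy)-1,2,4-trihydroxycyclohexyl]methyl benzoate F2. Condensation of F2 with 3,5-di-tert-butyl-1,2-benzoquinone, prototropic shift and hydrolysis with aqueous oxalic acid should give the ketone and come back to the route at 10.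

3. Step 5. Hydride may be delivered from the tertiary C2 alkoxide instead of the C5 alkoxide, which would mean poor facial selectivity at C3. The fallback ties the hydride donor to the C5 oxygen only and sets out from 8. Chlorodi(propan-2-yl)silane and imidazole (DMF, 0 °C) should silylate the secondary hydroxyl selectively, giving [(1S,3R,4R,6R)-3-(benzoyloxy)-4-{[di(propan-2-yl)silyl]oxy}-1-hydroxy-6-nitro-2-oxocyclohexyl]methyl benzoate F3. SnCl4 (1.1 equiv, CH2Cl2, −78 °C) should then activate the C3 ketone for intramolecular hydride transfer from silicon on the face of the axial C5 oxygen (1,3-anti). Because the trans-1,3-diol cannot be bridged by one silicon atom, the silicon should take up chloride and give the C5 O-[chlorodi(propan-2-yl)silyl] ether of 9 F4, which is not isolated. Cleavage of the silicon–oxygen bond with HF·pyridine in the same flask comes back to the route at 9.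

Further compounds
F1 | step 4 | (Z)-3-oxo-2-[(trimethylsilyl)oxy]but-1-ene-1,4-diyl dibenzoate | O=C(OCC(=O)/C(O[Si](C)(C)C)=C/OC(=O)c1ccccc1)c1ccccc1
F2 | step 6 | [(1S,2S,3R,4R,6R)-6-amino-3-(benzoyloxy)-1,2,4-trihydroxycyclohexyl]methyl benzoate | O=C(OC[C@@]1(O)[C@H](N)C[C@@H](O)[C@@H](OC(=O)c2ccccc2)[C@@H]1O)c1ccccc1
F3 | step 5 | [(1S,3R,4R,6R)-3-(benzoyloxy)-4-{[di(propan-2-yl)silyl]oxy}-1-hydroxy-6-nitro-2-oxocyclohexyl]methyl benzoate | O=C(OC[C@@]1(O)[C@H]([N+](=O)[O-])C[C@@H](O[SiH](C(C)C)C(C)C)[C@@H](OC(=O)c2ccccc2)C1=O)c1ccccc1
F4 | step 5 | C5 O-[chlorodi(propan-2-yl)silyl] ether of 9 | O=C(OC[C@@]1(O)[C@H]([N+](=O)[O-])C[C@@H](O[Si](Cl)(C(C)C)C(C)C)[C@@H](OC(=O)c2ccccc2)[C@@H]1O)c1ccccc1
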